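The ratio of charged free monomer to charged initiator is the chain length at complete conversion if each initiator begins one chain. It is 196 for dusk and 550 for midnight, and I call it the charge ratio. The average length is then the charge ratio times the fraction in chains.

| flask | free monomer | initiator | remark | time |
|---|---|---|---|---|
| north-west | 0.055 M | 0.077 mM | run made earlier |  |
| south-east | 0.055 M | 0.24 mM | run made earlier |  |
| dusk | 0.055 M | 0.28 mM |  | 30 h |
| midnight | 0.055 M | 0.10 mM |  | 30 h |

| run | time / h | monomer in chains / % |
|---|---|---|
| north-west | 1.50 | 2.5 |
| north-west | 3.00 | 4.0 |
| north-west | 5.00 | 6.5 |
| north-west | 8.00 | 10.5 |
| north-west | 12.0 | 15.7 |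
| north-west | 20.0 | 23.8 |
| south-east | 1.33 | 5.1 |
| south-east | 4.00 | 15.4 |
| south-east | 8.00 | 27.5 |
| south-east | 12.0 | 36.5 |
| south-east | 15.0 | 41.9 |
| south-east | 20.0 | 48.3 |

(each reading ± 0.3 percentage points)

- which of the two ends with the longer chains by the average number of monomer units in a chain (chains begun, living or dead) ("neither" if they lie within 10%) (dusk / midnight / neither)
- average number of monomer units in a chain (chains begun, living or dead) at the end, dusk
- average number of monomer units in a chain (chains begun, living or dead) at the end, midnight

- the average divides the monomer in chains by the number of chains begun, living and dead together
- steps under discussion: free monomer + living end -> monomer in chains + living end; free monomer + initiator -> living end + monomer in chains; 2 initiator -> spent initiator; monomer in chains + living end -> free monomer + living end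
- the earlier runs do not show the number of chains; that part of a forecast is a guess

The earlier runs rise nearly in step with c(initiator) × time, so I read each flask from the south-east run at the equal product. Midnight at 30 h matches south-east at 12.5 h, close to the reading of 36.5% at 12.0 h, which gives a length near 201. Dusk matches south-east at 35.0 h, past the last reading. I treated the approach as pseudo-first-order: successive south-east gains shrink by a factor 0.744, which points to a plateau near 62.6%. That puts dusk at 57.9% and its length near 114.

The forecast chose midnight, with 120 for dusk and 210 for midnight, both higher than my figures, and added that “the chain count remains a guess”. The flasks gave midnight, with 117 for dusk and 210 for midnight.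

    free monomer + living end → monomer in chains + living end, rate k1*[living end]*[free monomer] (k = 300 L mol⁻¹ h⁻¹)
    free monomer + initiator → living end + monomer in chains (k = 74.0 L mol⁻¹ h⁻¹)
    2 initiator → spent initiator (k = 250 L mol⁻¹ h⁻¹)
    monomer in chains + living end → free monomer + living end, rate k4*[living end] as long as [monomer in chains] is above zero (k = 5.90 h⁻¹)

Midnight's chains were longer than dusk's mainly because midnight held less initiator: given dusk's initiator charge, its length of 210 became 117. Midnight's larger charge ratio outweighed dusk's higher conversion, 58.8% in chains against 37.9%. The fork to spent initiator made no difference to dusk's length. A further flask like midnight, with 4.0 × 10⁻⁵ M of initiator, had a charge ratio of 1380; with 19.3% in chains, that ratio gave its simulated length of 266.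

The data were computed from invented constants.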